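## Retrosynthetic overview

- **Feature:** the plan rests on the tertiary carbinol C4 of the oxolane ring (O1–C2–C3–C4–C5). Its benzylic carbon C7' lies on the same ring face as C9 on C3 and the aryl group on C2, so C7' must reach the more hindered face of a C4 carbonyl.
- **Endgame:** target ⇒ debenzylation and reductive opening of C7'–O (through the p-quinone methide of the only free phenol) ⇒ cis-fused 1-hydroxy-3,7-dioxabicyclo[3.3.0]octane ⇒ Norrish–Yang C4–C7' closure ⇒ 2,3-cis oxolan-4-one whose C9 oxygen carries the guaiacylmethyl group.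
- **Ketone:** ketone ⇒ oxidation, ionic reduction of a hemiketal (sets C2) and aryl–C2 bond formation ⇒ lithiated cis-dihydrobenzofuran plus a (3S,4S)-lactone. The lactone comes from (S)-3-hydroxy-γ-butyrolactone by trans dianion alkylation (C3–C9) with an arylmethoxymethyl chloride made from vanillin.
- **cis-Dihydrobenzofuran:** ⇒ rhodium carbene 1,5 C–H insertion ⇒ aryl diazoacetate from 4-bromo-2-methoxyphenol, 4-(benzyloxy)-3-methoxybenzyl alcohol and dimethyl oxalate.
- **Ring order:** the dihydrobenzofuran ring forms in step 13. The oxolane ring is carried over from the lactone and fixed as an ether in step 17. The temporary second oxolane closes in step 20 and reopens in step 22.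

Key step: step 20

**Remark (locants):** the oxolane is O1, C2 (aryl), C3 (bearing C9), C4, C5. C7' is the benzylic carbon bound to C4. Double-primed locants belong to the dihydrobenzofuran (O1'', C2'' aryl, C3'' bearing CH2O).

**Remark (abbreviations):** DBF* = (2R,3R)-2-[4-(benzyloxy)-3-methoxyphenyl]-3-[(tert-butyldiphenylsilyloxy)methyl]-7-methoxy-2,3-dihydro-1-benzofuran-5-yl (2'',3''-cis). G* = 3-methoxy-4-(triisopropylsilyloxy)phenyl.

**Remark (protecting groups):** TES on C4–O falls to mild acid. TBDPS on the primary alcohol and aryl TIPS fall to fluoride. Benzyl on the other phenol is removed last by hydrogenolysis. As a result only C4–OH is free at the oxidation, and only the phenol para to C7' is free at the ring opening.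

**Assumption:** Rh2(S-PTTL)4 is taken to give the (2R,3S) ester, by analogy with related 2-(benzyloxy)aryl diazoacetates. If the sense is opposite, Rh2(R-PTTL)4 is used with no other change. Any residual minor enantiomer becomes a separable diastereomer after the coupling with the enantiopure lactone.

**Assumption:** 4-(benzyloxy)-3-methoxybenzyl alcohol is taken as commercial. Otherwise it follows from vanillin by benzylation and NaBH4 reduction.

## Fragment 1: arylmethoxymethyl chloride

Step 1
Reactants: 1 vanillin (4-hydroxy-3-methoxybenzaldehyde)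
Product: 2 3-methoxy-4-(triisopropylsilyloxy)benzaldehyde
Conditions: TIPSCl, imidazole, DMF, rt
Reagents that add atoms: chlorotriisopropylsilane, CC(C)[Si](Cl)(C(C)C)C(C)C
Why: Imidazole-promoted O-silylation of the phenol; the hindered aryl TIPS ether should outlast LiN(i-Pr)2, the aryllithium and BF3·OEt2 of later steps and fall to fluoride while the benzyl ether on the other phenol stays.

Step 2
Reactants: 2 3-methoxy-4-(triisopropylsilyloxy)benzaldehyde
Product: 3 [3-methoxy-4-(triisopropylsilyloxy)phenyl]methanol
Conditions: NaBH4, EtOH–THF, 0 °C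
Reagents that add atoms: none
Why: Borohydride reduction of the aldehyde, to which the aryl silyl ether is inert at 0 °C.

Step 3
Reactants: 3 [3-methoxy-4-(triisopropylsilyloxy)phenyl]methanol; 4 chloromethyl methyl sulfide
Product: 5 methylthiomethyl ether of 3 (G*–CH2–O–CH2–SMe)
Conditions: NaH, NaI (cat.), THF, 0 °C → rt
Reagents that add atoms: none
Why: Iodide-catalysed Williamson etherification of the sodium alkoxide gives the methylthiomethyl ether, a storable precursor of the alkoxymethyl chloride that spares the electron-rich benzylic alcohol the HCl/formaldehyde conditions it would not survive; the new OCH2 carbon is the future C9.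

Step 4
Reactants: 5 methylthiomethyl ether G*–CH2–O–CH2–SMe
Product: 6 arylmethoxymethyl chloride G*–CH2–O–CH2–Cl (used crude at once)
Conditions: SO2Cl2 (1.0 equiv), CH2Cl2, −78 °C; volatiles removed in vacuo
Reagents that add atoms: sulfuryl chloride, O=S(=O)(Cl)Cl
Why: Chlorinolysis of the O,S-acetal (S-chlorination, then collapse of the chlorosulfonium ion to the α-chloro ether), the method established for p-methoxybenzyloxymethyl chloride, which at −78 °C should outrun ring chlorination.

## Fragment 2: lactone

Step 5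
Reactants: 7 (S)-3-hydroxy-γ-butyrolactone [(4S)-4-hydroxyoxolan-2-one]; 6 arylmethoxymethyl chloride G*–CH2–O–CH2–Cl
Product: 9 (3S,4S)-4-hydroxy-3-[(G*-methoxy)methyl]oxolan-2-one (3,4-trans), via dilithio dianion 8 (not isolated)
Conditions: LiN(i-Pr)2 (2.2 equiv), THF, −78 °C; then 6, −78 → −40 °C; then AcOH
Reagents that add atoms: none
Why: Fráter–Seebach-type alkylation of the β-alkoxide enolate dianion, known to be trans-selective for this lactone: the electrophile approaches the enolate face opposite the C4 lithium alkoxide, which sets C3 as S (C9 trans to C4–O), and C-alkylation of the enolate is faster than O-alkylation of the alkoxide at low temperature.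

Step 6
Reactants: 9 (3S,4S)-4-hydroxy-3-[(G*-methoxy)methyl]oxolan-2-one
Product: 10 (3S,4S)-3-[(G*-methoxy)methyl]-4-(triethylsilyloxy)oxolan-2-one
Conditions: TESCl, imidazole, CH2Cl2, 0 °C → rt
Reagents that add atoms: chlorotriethylsilane, CC[Si](Cl)(CC)CC
Why: Routine silylation; triethylsilyl is chosen because mild acid methanolysis later removes it without touching the TBDPS and aryl TIPS ethers, so that the C4 hydroxyl is the only one free before the oxidation.

## Fragment 3: cis-dihydrobenzofuran bromide

Step 7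
Reactants: 11 4-bromo-2-methoxyphenol
Product: 12 4-bromo-2-iodo-6-methoxyphenol
Conditions: N-iodosuccinimide, TsOH·H2O (cat.), MeCN, rt, dark
Reagents that add atoms: N-iodosuccinimide, O=C1CCC(=O)N1I
Why: Electrophilic aromatic iodination directed by the free hydroxyl group to its only open ortho position, the para position being blocked by bromine.

Step 8
Reactants: 13 4-(benzyloxy)-3-methoxybenzyl alcohol
Product: 14 4-(benzyloxy)-3-methoxybenzyl chloride
Conditions: SOCl2, CH2Cl2, 0 °C
Reagents that add atoms: thionyl chloride, O=S(Cl)Cl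
Why: Chlorodehydroxylation through the chlorosulfite, fast for an electron-rich benzylic alcohol at 0 °C; the chloride is used without storage.

Step 9
Reactants: 12 4-bromo-2-iodo-6-methoxyphenol; 14 4-(benzyloxy)-3-methoxybenzyl chloride
Product: 15 2-{[4-(benzyloxy)-3-methoxyphenyl]methoxy}-5-bromo-1-iodo-3-methoxybenzene
Conditions: K2CO3, n-Bu4NI (cat.), DMF, 50 °C
Reagents that add atoms: none
Why: Williamson O-alkylation of the hindered but acidic phenol by a reactive benzylic chloride.

Step 10
Reactants: 15 aryl iodide ether; 16 dimethyl oxalate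
Product: 18 methyl 2-(2-{[4-(benzyloxy)-3-methoxyphenyl]methoxy}-5-bromo-3-methoxyphenyl)-2-oxoacetate, via arylmagnesium chloride 17 (not isolated)
Conditions: i-PrMgCl·LiCl (1.05 equiv), THF, −30 °C; transferred into 16 (3 equiv), THF, −78 °C; then NH4Cl aq
Reagents that add atoms: none
Why: Iodine–magnesium exchange is far faster at C–I than at C–Br and is helped by the ortho alkoxy group, and inverse addition of the Grignard reagent to excess dimethyl oxalate at −78 °C stops at the α-keto ester because the tetrahedral adduct survives until the quench.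

Step 11
Reactants: 18 α-keto ester
Product: 19 N-tosylhydrazone of 18
Conditions: TsNHNH2, MeOH, 60 °C
Reagents that add atoms: p-toluenesulfonohydrazide, Cc1ccc(cc1)S(=O)(=O)NN
Why: Condensation of the activated keto group with the sulfonyl hydrazide; no acid is added, so the acid-labile dialkoxybenzyl aryl ether is safe.

Step 12
Reactants: 19 N-tosylhydrazone
Product: 20 methyl 2-(2-{[4-(benzyloxy)-3-methoxyphenyl]methoxy}-5-bromo-3-methoxyphenyl)-2-diazoacetate
Conditions: DBU, CH2Cl2, rt
Reagents that add atoms: none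
Why: Bamford–Stevens elimination: the hydrazone anion loses p-toluenesulfinate at room temperature to give the aryl diazoacetate, which the ester stabilises enough for isolation.

Step 13
Reactants: 20 aryl diazoacetate
Product: 21 methyl (2R,3S)-2-[4-(benzyloxy)-3-methoxyphenyl]-5-bromo-7-methoxy-2,3-dihydro-1-benzofuran-3-carboxylate (2,3-cis)
Conditions: Rh2(S-PTTL)4 {dirhodium tetrakis[N-phthaloyl-(S)-tert-leucinate]} (1 mol %), toluene, −78 → −60 °C
Reagents that add atoms: none
Why: Intramolecular 1,5 C–H insertion of the donor/acceptor rhodium carbene into the electron-rich benzylic ether C–H bond, a reaction known for 2-(benzyloxy)aryl diazoacetates to give the cis-2-aryl-3-carboxylate under kinetic control; the concerted insertion inside the chiral carboxylate pocket sets C2'' and C3'' together, cis and (2R,3S).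

Step 14
Reactants: 21 cis ester
Product: 22 {(2R,3R)-2-[4-(benzyloxy)-3-methoxyphenyl]-5-bromo-7-methoxy-2,3-dihydro-1-benzofuran-3-yl}methanol (2,3-cis)
Conditions: i-Bu2AlH (2.5 equiv), CH2Cl2, −78 → −20 °C; then KNaC4H4O6 aq
Reagents that add atoms: none
Why: Hydride reduction of the ester under cold, non-basic conditions, in which the intermediate aldehyde is reduced faster than it can enolise, so that the epimerisable cis C3'' centre is kept (the descriptor becomes R only through the change in priorities).

Step 15
Reactants: 22 cis alcohol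
Product: 23 DBF*–Br (tert-butyldiphenylsilyl ether of 22)
Conditions: TBDPSCl, imidazole, DMF, rt
Reagents that add atoms: tert-butylchlorodiphenylsilane, CC(C)(C)[Si](Cl)(c1ccccc1)c1ccccc1
Why: Routine silylation of the primary alcohol; TBDPS resists n-BuLi, BF3·OEt2 at −78 °C and the acid methanolysis of step 18.

## Coupling, key step and endgame

Step 16
Reactants: 23 DBF*–Br; 10 TES-protected lactone
Product: 25 hemiketal (3S,4S)-2-DBF*-3-[(G*-methoxy)methyl]-4-(triethylsilyloxy)oxolan-2-ol (C2 epimers; in equilibrium with the open hydroxy ketone; used crude), via aryllithium 24 (not isolated)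
Conditions: n-BuLi (1.05 equiv), THF, −78 °C; then 10 (1.1 equiv), −78 °C; then AcOH/THF at −78 °C
Reagents that add atoms: none
Why: Bromine–lithium exchange followed by 1,2-addition of the aryllithium to the lactone, as in C-aryl glycoside synthesis; the lithium hemiketal alkoxide persists at −78 °C, which prevents a second addition, and the cold acidic quench keeps the open β-alkoxy ketone tautomer from epimerising at C3 or eliminating.

Step 17
Reactants: 25 hemiketal
Product: 27 (2R,3R,4S)-2-DBF*-3-[(G*-methoxy)methyl]-4-(triethylsilyloxy)oxolane (2,3-cis; 3,4-trans), via oxocarbenium ion 26 (not isolated)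
Conditions: Et3SiH (5 equiv), BF3·OEt2 (2 equiv), CH2Cl2, −78 °C, short contact; then NaHCO3 aq
Reagents that add atoms: none
Why: Ionic reduction (reductive deoxygenation) of a cyclic aryl hemiketal, known to give 2,3-cis oxolane lignans at low temperature: the aryl-stabilised oxocarbenium ion adopts the envelope with C4–OSiEt3 pseudoaxial (electrostatic attraction) and the C3 side chain pseudoaxial (relief of strain against the coplanar aryl group), and hydride enters from inside the envelope, syn to C4–O and anti to C9, so that H-2 ends trans and the aryl group cis to C9 (C2 = R).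

Step 18
Reactants: 27 TES ether
Product: 28 (2R,3S,4S)-2-DBF*-3-[(G*-methoxy)methyl]oxolan-4-ol
Conditions: pyridinium p-toluenesulfonate (cat.), MeOH–CH2Cl2, 0 °C → rt
Reagents that add atoms: none
Why: Acid-catalysed methanolysis selective for the least hindered silicon; the primary TBDPS ether, the aryl TIPS ether and the benzylic ethers tolerate pyridinium p-toluenesulfonate.

Step 19
Reactants: 28 C4 alcohol
Product: 29 (2R,3R)-2-DBF*-3-[(G*-methoxy)methyl]oxolan-4-one (2,3-cis)
Conditions: Dess–Martin periodinane, NaHCO3 (solid), CH2Cl2, 0 °C → rt; filtration through pH-7-buffered silica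
Reagents that add atoms: none
Why: Dess–Martin oxidation in a bicarbonate-buffered, non-aqueous medium forms the ketone without enolising conditions, so that C3 (α to the carbonyl and β to an alkoxy leaving group) neither epimerises to the 2,3-trans isomer nor eliminates; 29 is irradiated at once.

Step 20
Reactants: 29 2,3-cis oxolan-4-one
Product: 31 cis-fused 1-hydroxy-3,7-dioxabicyclo[3.3.0]octane with the new C4–C7' bond [ring 1: O1/C2(DBF* endo)/C3/C4/C5; ring 2: C4/C7'(G*)/O/C9/C3; C4–OH and H-3 at the fusion; (2R,3R,4S); C7' epimers both carried on], via 1,5-biradical 30 (not isolated)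
Conditions: hν (medium-pressure Hg lamp, Pyrex, λ > 300 nm), degassed benzene (0.005 M), 15 °C, argon
Reagents that add atoms: none
Why: Excitation of the C4 carbonyl (n,π*) through Pyrex, where the aryl ethers hardly absorb, is followed by 1,6-hydrogen transfer from C7' (benzylic and α-oxygenated, weak C–H bond) to the carbonyl oxygen through a seven-membered transition state, and biradical 30 collapses by C4–C7' coupling. The closest known reaction type is the Norrish–Yang δ-hydrogen abstraction/cyclisation of β-alkoxy ketones, which is established for 4-[(arylmethoxy)methyl]oxolan-3-ones and gives furofurans hydroxylated at the ring fusion. The one ring that closes is the second oxolane (C4, C7', O, C9, C3), formed by radical–radical recombination of the 1,5-biradical and not by a polar closure. C4 is controlled by the C3 stereocentre through the three-atom tether C9–O–C7': only a cis 5–5 fusion can be reached, so C7' bonds on the C9 face and the hydroxyl ends on the opposite face (4S), while at C7' the aryl group should prefer the convex face, though either epimer serves because this centre becomes CH2 in step 22. The step needs hydrogen abstraction at C7' to win over α-cleavage and over other C–H bonds, and the substrate secures this because the γ atom of the chain is oxygen (no γ-hydrogen, no fragmenting 1,4-biradical), H-2 is a β-hydrogen out of reach of the carbonyl oxygen, and the remaining benzylic C–H bonds are too remote at high dilution. The neutral, base-free medium keeps the 2,3-cis relationship at C3 intact.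

Step 21
Reactants: 31 silylated bicycle
Product: 32 desilylated bicycle (free 4-hydroxy-3-methoxyphenyl group on C7'; free C3''–CH2OH; benzyl ether kept; C7' epimers)
Conditions: Bu4NF (3 equiv), AcOH (3 equiv), THF, 0 °C → rt
Reagents that add atoms: none
Why: Fluoride cleavage of both silyl ethers, buffered with acetic acid; the benzyl ether is untouched, which leaves the phenol para to C7' as the only free phenol of the molecule.

Step 22
Reactants: 32 desilylated bicycle
Product: 34 O-benzyl target [(2R,3R,4S)-oxolane with C3–CH2OH; C4–OH; C4–CH2(4-hydroxy-3-methoxyphenyl); benzyl ether on the C2'' aryl group], via p-quinone methide 33 (not isolated)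
Conditions: NaBH4 (10 equiv, in portions), 1 M NaOH aq–1,4-dioxane (1:1), 100 °C, argon; then NH4Cl aq
Reagents that add atoms: none
Why: Proposed new method: in hot alkali the phenolate para to C7' can expel the C9 alkoxide in a vinylogous elimination to give quinone methide 33, whose reclosure is only degenerate (or epimerises C7') while hydride addition at C7' is irreversible, so the equilibrium should drain to 34 with C4 untouched; the C2–O1 and C2''–O1'' bonds stay closed because their para oxygens are alkylated and cannot give a neutral quinone methide; the closest known reaction type is the borohydride deoxygenation of p-hydroxybenzyl alcohols and p-hydroxyaryl ketones in hot aqueous NaOH through quinone methides, here extended to a cyclic p-hydroxybenzyl alkyl ether.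

Step 23
Reactants: 34 O-benzyl target
Product: 35 target CNP0284796.1
Conditions: H2 (1 atm), 10% Pd/C, EtOAc, rt, stopped at consumption of 34
Reagents that add atoms: none
Why: Catalytic hydrogenolysis of the aryl benzyl ether, which in a neutral aprotic solvent at 1 atm is much faster than cleavage of the 2-aryloxolane and 2-aryldihydrobenzofuran C–O bonds, as is usual for the last step in oxolane lignan and benzofuran neolignan work.

## Compound list

1 | vanillin | COc1cc(C=O)ccc1O | starting material
2 | 3-methoxy-4-(triisopropylsilyloxy)benzaldehyde | COc1cc(C=O)ccc1O[Si](C(C)C)(C(C)C)C(C)C | intermediate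
3 | [3-methoxy-4-(triisopropylsilyloxy)phenyl]methanol | COc1cc(CO)ccc1O[Si](C(C)C)(C(C)C)C(C)C | intermediate
4 | chloromethyl methyl sulfide | CSCCl | starting material
5 | methylthiomethyl ether of 3 | COc1cc(COCSC)ccc1O[Si](C(C)C)(C(C)C)C(C)C | intermediate
6 | arylmethoxymethyl chloride | COc1cc(COCCl)ccc1O[Si](C(C)C)(C(C)C)C(C)C | intermediate
7 | (S)-3-hydroxy-γ-butyrolactone | O=C1C[C@H](O)CO1 | starting material
8 | dilithio dianion of 7 | [Li]O[C@@H]1COC(O[Li])=C1 | intermediate
9 | (3S,4S)-4-hydroxy-3-[(G*-methoxy)methyl]oxolan-2-one | O=C1OC[C@@H](O)[C@@H]1COCc1ccc(O[Si](C(C)C)(C(C)C)C(C)C)c(OC)c1 | intermediate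
10 | TES ether of 9 | O=C1OC[C@@H](O[Si](CC)(CC)CC)[C@@H]1COCc1ccc(O[Si](C(C)C)(C(C)C)C(C)C)c(OC)c1 | intermediate
11 | 4-bromo-2-methoxyphenol | COc1cc(Br)ccc1O | starting material
12 | 4-bromo-2-iodo-6-methoxyphenol | COc1cc(Br)cc(I)c1O | intermediate
13 | 4-(benzyloxy)-3-methoxybenzyl alcohol | COc1cc(CO)ccc1OCc1ccccc1 | starting material
14 | 4-(benzyloxy)-3-methoxybenzyl chloride | COc1cc(CCl)ccc1OCc1ccccc1 | intermediate
15 | 2-{[4-(benzyloxy)-3-methoxyphenyl]methoxy}-5-bromo-1-iodo-3-methoxybenzene | COc1cc(Br)cc(I)c1OCc1ccc(OCc2ccccc2)c(OC)c1 | intermediate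
16 | dimethyl oxalate | COC(=O)C(=O)OC | starting material
17 | arylmagnesium chloride from 15 | COc1cc(Br)cc([Mg]Cl)c1OCc1ccc(OCc2ccccc2)c(OC)c1 | intermediate
18 | methyl aryl-2-oxoacetate | COC(=O)C(=O)c1cc(Br)cc(OC)c1OCc1ccc(OCc2ccccc2)c(OC)c1 | intermediate
19 | N-tosylhydrazone of 18 | COC(=O)C(=NNS(=O)(=O)c1ccc(C)cc1)c1cc(Br)cc(OC)c1OCc1ccc(OCc2ccccc2)c(OC)c1 | intermediate
20 | methyl aryl diazoacetate | COC(=O)C(=[N+]=[N-])c1cc(Br)cc(OC)c1OCc1ccc(OCc2ccccc2)c(OC)c1 | intermediate
21 | methyl (2R,3S)-cis-2-aryl-5-bromo-7-methoxy-2,3-dihydrobenzofuran-3-carboxylate | Brc1cc(OC)c2c(c1)[C@H](C(=O)OC)[C@H](c1ccc(OCc3ccccc3)c(OC)c1)O2 | intermediate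
22 | (2R,3R)-cis alcohol | Brc1cc(OC)c2c(c1)[C@H](CO)[C@H](c1ccc(OCc3ccccc3)c(OC)c1)O2 | intermediate
23 | DBF*–Br | Brc1cc(OC)c2c(c1)[C@H](CO[Si](c1ccccc1)(c1ccccc1)C(C)(C)C)[C@H](c1ccc(OCc3ccccc3)c(OC)c1)O2 | intermediate
24 | DBF*–Li | [Li]c1cc(OC)c2c(c1)[C@H](CO[Si](c1ccccc1)(c1ccccc1)C(C)(C)C)[C@H](c1ccc(OCc3ccccc3)c(OC)c1)O2 | intermediate
25 | hemiketal (C2 epimers) | OC1(c3cc(OC)c4c(c3)[C@H](CO[Si](c5ccccc5)(c5ccccc5)C(C)(C)C)[C@H](c3ccc(OCc5ccccc5)c(OC)c3)O4)OC[C@@H](O[Si](CC)(CC)CC)[C@@H]1COCc2ccc(O[Si](C(C)C)(C(C)C)C(C)C)c(OC)c2 | intermediate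
26 | oxocarbenium ion | CC[Si](CC)(CC)O[C@@H]1C[O+]=C(c3cc(OC)c4c(c3)[C@H](CO[Si](c5ccccc5)(c5ccccc5)C(C)(C)C)[C@H](c3ccc(OCc5ccccc5)c(OC)c3)O4)[C@H]1COCc2ccc(O[Si](C(C)C)(C(C)C)C(C)C)c(OC)c2 | intermediate
27 | (2R,3R,4S)-2,3-cis-3,4-trans oxolane TES ether | CC[Si](CC)(CC)O[C@@H]1CO[C@@H](c3cc(OC)c4c(c3)[C@H](CO[Si](c5ccccc5)(c5ccccc5)C(C)(C)C)[C@H](c3ccc(OCc5ccccc5)c(OC)c3)O4)[C@H]1COCc2ccc(O[Si](C(C)C)(C(C)C)C(C)C)c(OC)c2 | intermediate
28 | (2R,3S,4S)-oxolan-4-ol | O[C@@H]1CO[C@@H](c3cc(OC)c4c(c3)[C@H](CO[Si](c5ccccc5)(c5ccccc5)C(C)(C)C)[C@H](c3ccc(OCc5ccccc5)c(OC)c3)O4)[C@H]1COCc2ccc(O[Si](C(C)C)(C(C)C)C(C)C)c(OC)c2 | intermediate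
29 | (2R,3R)-2,3-cis oxolan-4-one (key-step precursor) | O=C1CO[C@@H](c3cc(OC)c4c(c3)[C@H](CO[Si](c5ccccc5)(c5ccccc5)C(C)(C)C)[C@H](c3ccc(OCc5ccccc5)c(OC)c3)O4)[C@H]1COCc2ccc(O[Si](C(C)C)(C(C)C)C(C)C)c(OC)c2 | intermediate
30 | 1,5-biradical (C4 and C7') | O[C]1CO[C@@H](c3cc(OC)c4c(c3)[C@H](CO[Si](c5ccccc5)(c5ccccc5)C(C)(C)C)[C@H](c3ccc(OCc5ccccc5)c(OC)c3)O4)[C@H]1CO[CH]c2ccc(O[Si](C(C)C)(C(C)C)C(C)C)c(OC)c2 | intermediate
31 | cis-fused 1-hydroxy-3,7-dioxabicyclo[3.3.0]octane (key-step product, C7' open) | COc1cc(C6[C@@]2(O)CO[C@@H](c3cc(OC)c4c(c3)[C@H](CO[Si](c5ccccc5)(c5ccccc5)C(C)(C)C)[C@H](c3ccc(OCc5ccccc5)c(OC)c3)O4)[C@H]2CO6)ccc1O[Si](C(C)C)(C(C)C)C(C)C | intermediate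
32 | desilylated bicycle (C7' open) | COc1cc(C6[C@@]2(O)CO[C@@H](c3cc(OC)c4c(c3)[C@H](CO)[C@H](c3ccc(OCc5ccccc5)c(OC)c3)O4)[C@H]2CO6)ccc1O | intermediate
33 | p-quinone methide | COC1=CC(=C[C@@]2(O)CO[C@@H](c3cc(OC)c4c(c3)[C@H](CO)[C@H](c3ccc(OCc5ccccc5)c(OC)c3)O4)[C@H]2CO)C=CC1=O | intermediate
34 | O-benzyl target | COc1cc(C[C@@]2(O)CO[C@@H](c3cc(OC)c4c(c3)[C@H](CO)[C@H](c3ccc(OCc5ccccc5)c(OC)c3)O4)[C@H]2CO)ccc1O | intermediate
35 | CNP0284796.1, (2R,3R,4S) oxolane, (2''R,3''R) dihydrobenzofuran | COc1cc(C[C@@]2(O)CO[C@@H](c3cc(OC)c4c(c3)[C@H](CO)[C@H](c3ccc(O)c(OC)c3)O4)[C@H]2CO)ccc1O | target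

## Step count and risks

Total step count: 23. Longest linear sequence: 16 steps (7, 9–23).

**1. Step 22 (reductive opening through the quinone methide).**
- Expulsion of an alkoxide from the phenolate may be too slow at 100 °C, so that the borohydride is lost to hydrolysis first.
- Reclosure by the C9 alkoxide may outrun hydride capture.
- A semipinacol-type shift driven by the C4 alkoxide may divert the quinone methide.
- Fallback (known chemistry): it sets out from 32 and comes back at 35. Heterogeneous hydrogenolysis (H2 1 atm, 10% Pd/C, EtOH, rt) is used, which is the established mono-opening of furofuran lignans at a benzylic C–O bond to give 2-aryl-4-benzyloxolanes.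
- The benzyl ether falls in the same operation, so 34 is bypassed. Hydrogen uptake is followed and the reaction is stopped after the first ring C–O cleavage.
- The C7'–O bond is expected to react first. Its aryl group is a free phenol and is expected on the convex face, whereas the C2 aryl group is endo and shielded.
- No new compound is made (F0).

**2. Step 20 (Norrish–Yang closure).**
- The excited ketone may be deactivated by charge-transfer quenching from the electron-rich aryl groups.
- α-Cleavage may lead to decarbonylation, or to photo-epimerisation at C3.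
- Back hydrogen transfer in the biradical may lower the efficiency.
- Fallback: it sets out from 29 and comes back at 35. It delivers oxygen, not carbon, to the open face.
  - Petasis methylenation (Cp2TiMe2, toluene, 65 °C, non-basic) gives the exocyclic alkene F1.
  - Epoxidation (mCPBA, NaHCO3, CH2Cl2, 0 °C) from the face anti to C9 and the C2 aryl group gives the spiro-epoxide F2, with its oxygen on the face of the future hydroxyl and its CH2 (the future C7') cis to C9.
  - 4-(Benzyloxy)-3-methoxyphenylmagnesium bromide F3, made from commercial 1-(benzyloxy)-4-bromo-2-methoxybenzene and Mg, opens the epoxide at the CH2 terminus with CuI catalysis (THF, −30 → 0 °C) to give the tertiary carbinol F4.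
  - Bu4NF/AcOH gives the desilylated carbinol F5.
  - H2 over Pd/C removes both aryl benzyl ethers and the 4-hydroxy-3-methoxybenzyl ether on the C9 oxygen to give 35.

**3. Step 17 (ionic reduction to the 2,3-cis oxolane).**
- The kinetic cis product may re-ionise at the benzylic C2–O bond and drift to the 2,3-trans isomer.
- Proton loss from the oxocarbenium ion may scramble C3.
- The Lewis acid may attack the dialkoxybenzyl-type ether or the C2''–O bond.
- Fallback: it sets out from 25 and comes back at 27. C2 is set by reagent control, and the ring is closed at C5, away from C2.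
  - The open hydroxy ketone tautomer of 25 is reduced by Corey–Bakshi–Shibata reduction [(S)-Me-CBS oxazaborolidine, BH3·SMe2, THF, −20 °C; aryl as the large group] to the (1R)-1-aryl-1,4-diol F6.
  - Selective sulfonylation of the primary hydroxyl (TsCl, Et3N, DMAP cat., CH2Cl2, 0 °C) gives the primary tosylate F7.
  - KOt-Bu (THF, 0 °C) closes the oxolane by a 5-exo-tet Williamson reaction with retention at C2.

Further compounds
F0 | step 22 | none | none
F1 | step 20 | (2R,3R)-2-DBF*-3-[(G*-methoxy)methyl]-4-methylideneoxolane | C=C1CO[C@@H](c3cc(OC)c4c(c3)[C@H](CO[Si](c5ccccc5)(c5ccccc5)C(C)(C)C)[C@H](c3ccc(OCc5ccccc5)c(OC)c3)O4)[C@H]1COCc2ccc(O[Si](C(C)C)(C(C)C)C(C)C)c(OC)c2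
F2 | step 20 | spiro-epoxide at C4 (oxygen anti to C9, CH2 cis to C9) | C1O[C@@]12CO[C@@H](c3cc(OC)c4c(c3)[C@H](CO[Si](c5ccccc5)(c5ccccc5)C(C)(C)C)[C@H](c3ccc(OCc5ccccc5)c(OC)c3)O4)[C@H]2COCc6ccc(O[Si](C(C)C)(C(C)C)C(C)C)c(OC)c6
F3 | step 20 | 4-(benzyloxy)-3-methoxyphenylmagnesium bromide | COc1cc([Mg]Br)ccc1OCc1ccccc1
F4 | step 20 | tertiary carbinol with C7'H2–[4-(benzyloxy)-3-methoxyphenyl] and C9–O–CH2–G* | COc1cc(C[C@@]2(O)CO[C@@H](c3cc(OC)c4c(c3)[C@H](CO[Si](c5ccccc5)(c5ccccc5)C(C)(C)C)[C@H](c3ccc(OCc5ccccc5)c(OC)c3)O4)[C@H]2COCc6ccc(O[Si](C(C)C)(C(C)C)C(C)C)c(OC)c6)ccc1OCc1ccccc1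
F5 | step 20 | desilylated carbinol | COc1cc(C[C@@]2(O)CO[C@@H](c3cc(OC)c4c(c3)[C@H](CO)[C@H](c3ccc(OCc5ccccc5)c(OC)c3)O4)[C@H]2COCc6ccc(O)c(OC)c6)ccc1OCc1ccccc1
F6 | step 17 | (1R)-1-DBF*-2-[(G*-methoxy)methyl]-3-(triethylsilyloxy)butane-1,4-diol | O[C@@H](c3cc(OC)c4c(c3)[C@H](CO[Si](c5ccccc5)(c5ccccc5)C(C)(C)C)[C@H](c3ccc(OCc5ccccc5)c(OC)c3)O4)[C@@H](COCc2ccc(O[Si](C(C)C)(C(C)C)C(C)C)c(OC)c2)[C@H](O[Si](CC)(CC)CC)CO
F7 | step 17 | primary tosylate of F6 | O[C@@H](c3cc(OC)c4c(c3)[C@H](CO[Si](c5ccccc5)(c5ccccc5)C(C)(C)C)[C@H](c3ccc(OCc5ccccc5)c(OC)c3)O4)[C@@H](COCc2ccc(O[Si](C(C)C)(C(C)C)C(C)C)c(OC)c2)[C@H](O[Si](CC)(CC)CC)COS(=O)(=O)c2ccc(C)cc2
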